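(The data come from a simulation with made-up constants, noise included.)

Follow one molecule of coupling partner through Saturday's flask, the flask asked about, and through Sunday's run, which has the same substrate and initiator charges: if each partner molecule leaves as one product, product stops where partner stops.

| flask | substrate | coupling partner | initiator | temperature | remark | time |
|---|---|---|---|---|---|---|
| Saturday's | 0.80 M | 0.56 M | 40 mM | 20 °C | the very flask that is asked about, followed so far |  |
| Sunday's | 0.80 M | 0.84 M | 40 mM | 5 °C | run made earlier |  |
| flask | 0.80 M | 0.560 M | 40 mM | 20 °C |  | 4.0 min |

| run | time / min | product / % |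
|---|---|---|
| Saturday's | 0.200 | 66.8 |
| Saturday's | 0.333 | 70.2 |
| Saturday's | 0.500 | 68.7 |
| Saturday's | 0.833 | 69.4 |
| Saturday's | 1.33 | 69.2 |
| Saturday's | 2.50 | 69.1 |
| Sunday's | 0.333 | 89.1 |
| Sunday's | 0.417 | 94.1 |
| Sunday's | 0.667 | 100.1 |
| Sunday's | 1.00 | 99.6 |
| Sunday's | 2.00 | 98.4 |
| Sunday's | 3.00 | 100.1 |

(readings scatter by 1 percentage point)

- blue: at 4.0 min take out 90% of the product then present, then wait 8.0 min
- red: at 4.0 min raise the temperature by 25 K, then wait 8.0 min
- ochre: change nothing and wait 8.0 min more
- amber: at 4.0 min add coupling partner, 50.0% of the amount charged, then wait 8.0 min

- removed product is counted in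
- additions bring no volume worth counting

1. product, in percent of the substrate first charged, at 4.0 min
2. what to do for the largest gain in product; "none" if nothing gains more than 2 percentage points (blue / red / ochre / amber / none)
3. product present, with what was taken out counted in, in percent of the substrate first charged, after blue
4. product present, with what was taken out counted in, in percent of the substrate first charged, after red

Saturday's readings level off from 0.333 min at a mean of 69.3%, and Sunday's level off from 0.667 min at 99.5%, each reading with a scatter of 1 percentage point. Sunday's run stood at 5 °C against 20 °C and still ended higher, so the colder bath did not keep it from the whole substrate charge. The partner charge, taken as a fraction of the substrate charge, is the other setting that differs between the two: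

Saturday's flask: 0.56 M / 0.80 M = 70.0%

Sunday's run: 0.84 M / 0.80 M = 105%

The first share is the partner ceiling, the part of the substrate charge that can become product at one partner per product while partner is the limiting reagent. Saturday's flask ends near its ceiling because partner is its smaller charge, whereas Sunday's run ends near the whole substrate charge because its partner is the larger charge.

The reckoning here therefore puts the flask at 70.0% at 4.0 min, later than the level began, and amber lifts the total partner charged, as a share of the substrate charge, to 105%.

The forecast gives 69.4%, a little under that ceiling, with 69.6% after blue, 69.3% after red, and amber as the best choice, on the ground that “the plateau is most simply partner exhaustion”.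

The flask gives 70.0% at 4.0 min, with 0% of its partner free at 4.00 min.

    initiator → 2 initiating radical (k = 0.00264 /s, Ea = 88.0 kJ/mol)
    first chain carrier → ended carrier (k = 140 /s, Ea = 68.0 kJ/mol)
    substrate + initiating radical → capped initiator + first chain carrier (k = 1.00 × 10⁵ /M/s, Ea = 23.0 kJ/mol)
    2 first chain carrier → ended chains (k = 1.00 × 10⁸ /M/s, Ea = 14.0 kJ/mol)
    substrate + second chain carrier → by-product + first chain carrier (k = 43400 /M/s, Ea = 16.0 kJ/mol)
    coupling partner + first chain carrier → product + second chain carrier (k = 4.89 × 10⁵ /M/s, Ea = 29.0 kJ/mol)
    (constants at 20 °C)

Blue gives 70.0% and red 70.0%, a gain of 0 points and 0 points, while amber gains 25 points, with 25.3% of the substrate free at 4.00 min. In this flask, with the other amounts and the time held, partner charges of 0.520 M and 0.600 M move the product at 4.0 min by 5 points. A neighbouring flask, the same but for 0.34 M of partner, has the ceiling 42.5%, and it holds 42.5% of product at 4.00 min, with 0% of its partner and 53% of its substrate left.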